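The route rests on cutting the central dihydropyran at O–C2 and C2–C3. C2 (the O–CH carbon that carries the second quinolone) is an aldehyde carbon. C3 with its CMe2–O arm is a masked 2-methylallyl unit. The precursor is therefore one atom smaller: an enantiopure trans-2-isopropenyl-3-isobutenyl-2,3-dihydrofuro[3,2-c]quinolinone. In the key step Pd(0)/InI opens its allylic C–O bond to an allylindium, which adds to a 3-formyl-4-hydroxyquinolone. Acid then closes both pyrans. One operation joins the halves, inserts one carbon into the furan ring and sets two stereocentres from the one made by asymmetric Michael addition. Mukaiyama hydration ends the synthesis.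

Key step: step 7

Remark on locants: O1, C2, C3 and C4 denote the atoms of the central 3,4-dihydro-2H-pyran ring, counted from its oxygen.
Assumption: the sense of induction in step 4 is taken by analogy with related enone additions of cyclic 1,3-dicarbonyl compounds. The pseudoenantiomeric cinchona amine is used if the opposite sense is found.

Step 1
Reactants: 1 2,3-dimethoxyaniline
Product: 3 2,3-dimethoxy-N-methylaniline, via N-(methoxymethyl)aniline 2 (not isolated)
Conditions: (CH2O)n, NaOMe, MeOH, rt; then NaBH4, reflux
Reagents that add atoms: paraformaldehyde (as formaldehyde), C=O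
Why: Reductive monomethylation: the N-(methoxymethyl)aniline formed with formaldehyde and methoxide is reduced by borohydride, and the sequence should stop at the secondary amine.

Step 2
Reactants: 3 2,3-dimethoxy-N-methylaniline; 4 bis(2,4,6-trichlorophenyl) malonate
Product: 5 4-hydroxy-7,8-dimethoxy-1-methylquinolin-2(1H)-one
Conditions: PhBr, reflux
Reagents that add atoms: none
Why: Cyclocondensation with an activated aryl malonate: N-acylation is followed by intramolecular Friedel–Crafts-type acylation at the only free ortho position, which lies para to a methoxy group.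

Step 3
Reactants: 5 4-hydroxy-7,8-dimethoxy-1-methylquinolin-2(1H)-one
Product: 7 4-hydroxy-7,8-dimethoxy-1-methyl-2-oxo-1,2-dihydroquinoline-3-carbaldehyde, via enaminone 6 (not isolated)
Conditions: Me2NCH(OMe)2, toluene, 90 °C; then 1 M NaOH, rt; HCl to pH 2
Reagents that add atoms: N,N-dimethylformamide dimethyl acetal, COC(OC)N(C)C; water, O
Why: Aminomethylenation of the nucleophilic C-3 by the amide acetal, followed by enaminone hydrolysis, amounts to a C-formylation of the cyclic 1,3-dicarbonyl unit.

Step 4
Reactants: 5 4-hydroxy-7,8-dimethoxy-1-methylquinolin-2(1H)-one; 8 (3E)-6-methylhepta-3,5-dien-2-one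
Product: 9 (R)-4-hydroxy-7,8-dimethoxy-1-methyl-3-(6-methyl-2-oxohept-5-en-4-yl)quinolin-2(1H)-one
Conditions: 9-amino(9-deoxy)epi-quinidine (20 mol %), TFA (40 mol %), CH2Cl2, rt
Reagents that add atoms: none
Why: Iminium-catalysed asymmetric Michael addition of a cyclic 1,3-dicarbonyl to an enone: the chiral primary amine shields one face of the iminium ion and sets the stereocentre (later C4), and the δ,δ-dimethyl terminus should block 1,6-addition.

Step 5
Reactants: 9 (R)-Michael adduct
Product: 10 (2R,3R)-2-acetyl-6,7-dimethoxy-5-methyl-3-(2-methylprop-1-enyl)-2,3-dihydrofuro[3,2-c]quinolin-4(5H)-one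
Conditions: I2, K2CO3, MeCN, 0 °C to rt
Reagents that add atoms: none
Why: Iodine-mediated oxidative cyclisation of a 1,3-dicarbonyl Michael adduct (enolate iodination, then intramolecular O-alkylation at the internal α-carbon of the ketone): enolate iodination should outrun attack on the alkene, and the new epimerisable C-2 should settle trans to the C-3 substituent.

Step 6
Reactants: 10 (2R,3R)-2-acetyl dihydrofuroquinolinone
Product: 11 (2R,3R)-6,7-dimethoxy-5-methyl-3-(2-methylprop-1-enyl)-2-(prop-1-en-2-yl)-2,3-dihydrofuro[3,2-c]quinolin-4(5H)-one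
Conditions: Ph3PCH3Br, KOtBu, THF, 0 °C to rt
Reagents that add atoms: methyltriphenylphosphonium bromide, C[P+](c1ccccc1)(c1ccccc1)c1ccccc1.[Br-]
Why: Wittig methylenation takes the ketone and leaves the vinylogous carbamate carbonyl untouched; epimerisation at C-2 is harmless because this centre is rebuilt in step 7.

Step 7
Reactants: 11 (2R,3R)-2-isopropenyl dihydrofuroquinolinone; 7 3-formyl-4-hydroxyquinolinone
Product: 15 (2R,3S,4S) cis-fused bis(pyrano[3,2-c]quinolinone) bearing a 4-(2-methylprop-1-enyl) group, via allylindium species 12 (not isolated), via homoallylic alcohol 13 (not isolated), via ring-expanded pyran 14 (not isolated)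
Conditions: Pd(PPh3)4 (5 mol %), InI, THF, rt; then CSA (20 mol %), CH2Cl2, 0 °C to rt
Reagents that add atoms: none
Why: Pd(0) ionises the allylic C2–O bond of 11 (the leaving group is a vinylogous carboxylate), InI reduces the π-allyl complex to allylindium 12, which stays tied to the liberated oxygen, and 12 adds to aldehyde 7 through its γ-carbon (the old furan C-2) in a closed six-membered transition state, so that the aldehyde carbon ends up between O and that carbon once acid turns carbinol 13 into the o-quinone methide of the second quinolone and the freed 4-OH adds to it. The closest known reaction type is the Pd/In(I) umpolung carbonyl allylation with allylic esters and aryl ethers, followed by o-quinone-methide oxa-Michael addition and the acid cyclisation of isoprenyl phenols to 2,2-dimethylchromans. The central pyran closes by 6-exo-trig attack of O on the exocyclic methide carbon, and the second pyran closes by 6-exo-trig Markovnikov attack of the other 4-OH on the protonated isopropenyl group. C4 is carried over from 11; C3 is set because indium is held on the face of the quinolone oxygen, which delivers the aldehyde syn to that aryl group and gives the 3,4-trans relation, and acid can correct leakage by equilibration through the 2H-pyran; C2 is set on closure, where the C3 substituent sits pseudo-axial next to the gem-dimethyl group and O adds on its own face to give the cis fusion. The step needs γ- over α-attack, secured by indium residing on the primary CH2 terminus, and it needs activation of the carbinol and of the 1,1-disubstituted alkene without loss of the trisubstituted side-chain alkene, secured by the much easier ionisation of the doubly activated carbinol, catalytic acid and low temperature.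

Step 8
Reactants: 15 (2R,3S,4S) isobutenyl dimer
Product: 16 target CNP0160874.2 (2R,3S,4S; 4-(2-hydroxy-2-methylpropyl) side chain)
Conditions: Co(acac)2 (20 mol %), PhSiH3, O2 (1 atm), THF/iPrOH, rt
Reagents that add atoms: dioxygen, O=O
Why: Mukaiyama hydration (metal-hydride hydrogen-atom transfer, O2 capture, reduction) places OH at the tertiary carbon of the only isolated alkene under neutral conditions, so the acid-labile O1–C2 bond and the three stereocentres are not touched.

Compound list
1 | 2,3-dimethoxyaniline | Nc1cccc(OC)c1OC | starting material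
2 | N-(methoxymethyl)-2,3-dimethoxyaniline | COCNc1cccc(OC)c1OC | intermediate
3 | 2,3-dimethoxy-N-methylaniline | CNc1cccc(OC)c1OC | intermediate
4 | bis(2,4,6-trichlorophenyl) malonate | O=C(CC(=O)Oc1c(Cl)cc(Cl)cc1Cl)Oc1c(Cl)cc(Cl)cc1Cl | starting material
5 | 4-hydroxy-7,8-dimethoxy-1-methylquinolin-2(1H)-one | COc1ccc2c(O)cc(=O)n(C)c2c1OC | intermediate
6 | 3-[(dimethylamino)methylidene]-7,8-dimethoxy-1-methylquinoline-2,4(1H,3H)-dione | COc1ccc2C(=O)C(=CN(C)C)C(=O)N(C)c2c1OC | intermediate
7 | 4-hydroxy-7,8-dimethoxy-1-methyl-2-oxo-1,2-dihydroquinoline-3-carbaldehyde | COc1ccc2c(O)c(C=O)c(=O)n(C)c2c1OC | intermediate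
8 | (3E)-6-methylhepta-3,5-dien-2-one | CC(=O)/C=C/C=C(C)C | starting material
9 | (R)-4-hydroxy-7,8-dimethoxy-1-methyl-3-(6-methyl-2-oxohept-5-en-4-yl)quinolin-2(1H)-one (in equilibrium with its cyclic hemiketal) | COc1ccc2c(O)c([C@@H](C=C(C)C)CC(C)=O)c(=O)n(C)c2c1OC | intermediate
10 | (2R,3R)-2-acetyl-6,7-dimethoxy-5-methyl-3-(2-methylprop-1-enyl)-2,3-dihydrofuro[3,2-c]quinolin-4(5H)-one (trans) | COc1ccc2c3O[C@@H](C(C)=O)[C@H](C=C(C)C)c3c(=O)n(C)c2c1OC | intermediate
11 | (2R,3R)-6,7-dimethoxy-5-methyl-3-(2-methylprop-1-enyl)-2-(prop-1-en-2-yl)-2,3-dihydrofuro[3,2-c]quinolin-4(5H)-one (trans) | COc1ccc2c3O[C@@H](C(C)=C)[C@H](C=C(C)C)c3c(=O)n(C)c2c1OC | intermediate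
12 | ring-opened 2-methylallylindium(III) iodide, indium bound to CH2 and to the quinolone 4-oxygen | COc1ccc2c3O[In](I)CC(C)=C[C@H](C=C(C)C)c3c(=O)n(C)c2c1OC | intermediate
13 | seco homoallylic alcohol: both quinolone 4-OH groups free, carbinol carbon between the second quinolone and C3 (carbinol centre not defined) | COc1ccc2c(O)c(c(=O)n(C)c2c1OC)[C@@H](C=C(C)C)[C@H](C(C)=C)C(O)c1c(O)c2ccc(OC)c(OC)c2n(C)c1=O | intermediate
14 | (3R,4S)-2-(4-hydroxy-7,8-dimethoxy-1-methyl-2-oxoquinolin-3-yl)-7,8-dimethoxy-6-methyl-4-(2-methylprop-1-enyl)-3-(prop-1-en-2-yl)-3,4-dihydro-2H-pyrano[3,2-c]quinolin-5(6H)-one (C2 epimers interconvert) | COc1ccc2c3c(c(=O)n(C)c2c1OC)[C@@H](C=C(C)C)[C@H](C(C)=C)C(O3)c1c(O)c2ccc(OC)c(OC)c2n(C)c1=O | intermediate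
15 | (2R,3S,4S)-7,8-dimethoxy-6-methyl-4-(2-methylprop-1-enyl)-3,4-dihydro-2H-pyrano[3,2-c]quinolin-5(6H)-one whose C2–C3 bond is cis-fused to C4–C3 of a 7,8-dimethoxy-2,2,6-trimethyl-3,4-dihydro-2H-pyrano[3,2-c]quinolin-5(6H)-one (H-3/H-4 trans, H-2/H-3 cis) | COc1ccc2c3c(c(=O)n(C)c2c1OC)[C@@H](C=C(C)C)[C@H]1[C@@H](O3)c2c(c3ccc(OC)c(OC)c3n(C)c2=O)OC1(C)C | intermediate
16 | CNP0160874.2: as 15 but with a 4-(2-hydroxy-2-methylpropyl) group (2R,3S,4S) | COc1ccc2c3c(c(=O)n(C)c2c1OC)[C@@H](CC(C)(C)O)[C@H]1[C@@H](O3)c2c(c3ccc(OC)c(OC)c3n(C)c2=O)OC1(C)C | target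

Total step count: 8. Longest linear sequence: 7 (steps 1, 2, 4, 5, 6, 7, 8).

Steps most likely to fail

Step 7. The allyl-metal may be lost by protonolysis through the acidic 4-OH of the aldehyde or by β-hydride elimination towards the stereocentre before the C–C bond forms. The acid phase may also drift towards closure onto the side-chain alkene or towards the trans ring fusion. The fallback sets out from 11 and separates donor formation from the union. Pd-catalysed borylative opening of the allylic C–O bond with B2pin2 should give the isolable, proton-tolerant linear allylboronate F1. A thermal type-I allylboration of 7 through a closed chair, followed by the same catalytic acid treatment, comes back to the route at 15.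

Step 4. Iminium formation with the cross-conjugated dienone may be slow, 1,6-addition may compete, and facial selectivity may be poor. The fallback sets out from 5 and moves the enantio-determining event to the furan closure. Luche reduction of phorone gives 2,6-dimethylhepta-2,5-dien-4-ol F2. Acid-catalysed dehydrative C-3 alkylation of 5 with this alcohol gives the achiral bis(isobutenyl)methyl quinolone F3. An enantioselective Wacker-type 5-exo oxidative cyclisation (Pd(II), chiral bis(oxazoline) ligand, benzoquinone) then differentiates the two enantiotopic alkenes and comes back to the route at 11.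

Step 5. Electrophilic iodine may attack the trisubstituted alkene (iodoetherification by the 4-OH) instead of the enolate. The fallback sets out from 9 and removes the alkene first.
- Mukaiyama hydration gives the tertiary alcohol F4.
- TESOTf/2,6-lutidine, with hydrolysis of the labile 4-O-silyl group on work-up, gives the silyl ether F5.
- Iodine/K2CO3 cyclisation gives the acetyl dihydrofuran F6.
- Wittig methylenation gives the isopropenyl dihydrofuran F7.
- The Pd/InI union with 7 and acid closure give the silyl ether of the target F8.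
- TBAF comes back to the route at 16.

Further compounds
F1 | step 7 | (S)-configured ring-opened allylboronate: 4-hydroxyquinolinone bearing at C-3 a CH(isobutenyl)–CH=C(CH3)–CH2–Bpin chain | COc1ccc2c(O)c([C@@H](C=C(C)C)C=C(C)CB3OC(C)(C)C(C)(C)O3)c(=O)n(C)c2c1OC
F2 | step 4 | 2,6-dimethylhepta-2,5-dien-4-ol | CC(C)=CC(O)C=C(C)C
F3 | step 4 | 3-(2,6-dimethylhepta-2,5-dien-4-yl)-4-hydroxy-7,8-dimethoxy-1-methylquinolin-2(1H)-one | COc1ccc2c(O)c(C(C=C(C)C)C=C(C)C)c(=O)n(C)c2c1OC
F4 | step 5 | 4-hydroxy-3-(6-hydroxy-6-methyl-2-oxoheptan-4-yl)-7,8-dimethoxy-1-methylquinolin-2(1H)-one, configured as 9 | COc1ccc2c(O)c([C@@H](CC(C)(C)O)CC(C)=O)c(=O)n(C)c2c1OC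
F5 | step 5 | triethylsilyl ether of F4 | COc1ccc2c(O)c([C@@H](CC(C)(C)O[Si](CC)(CC)CC)CC(C)=O)c(=O)n(C)c2c1OC
F6 | step 5 | trans-2-acetyl-3-[2-methyl-2-(triethylsilyloxy)propyl] dihydrofuroquinolinone | COc1ccc2c3O[C@@H](C(C)=O)[C@H](CC(C)(C)O[Si](CC)(CC)CC)c3c(=O)n(C)c2c1OC
F7 | step 5 | trans-2-isopropenyl-3-[2-methyl-2-(triethylsilyloxy)propyl] dihydrofuroquinolinone | COc1ccc2c3O[C@@H](C(C)=C)[C@H](CC(C)(C)O[Si](CC)(CC)CC)c3c(=O)n(C)c2c1OC
F8 | step 5 | triethylsilyl ether of 16 | COc1ccc2c3c(c(=O)n(C)c2c1OC)[C@@H](CC(C)(C)O[Si](CC)(CC)CC)[C@H]1[C@@H](O3)c2c(c3ccc(OC)c(OC)c3n(C)c2=O)OC1(C)C
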